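**Plan**

- Numbering: ring A is the acylated resorcinol ring (C1' acyl, O2', C3' prenyl, O4'), ring B is the catechol ring, Cα is the carbinol carbon.
- Retrosynthetic cuts, in order: the four O–Si bonds; the C3'–CH2 bond of the prenyl group (back to an O2'–C(CH3)2CH=CH2 ether); the C1'–C(=O) bond (aryllithium plus Weinreb amide); the O2'–C(CH3)2 bond (bromophenol plus allyl carbonate).
- Forward: no ring is formed. The ring A bromide is O-(1,1-dimethylallyl)ated, lithiated and joined to the danshensu amide; the allyl group then moves from O2' to C3', and the silyl groups are removed.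
- Enabling feature: C3' of ring A lies ortho to O2', between the C2' and C4' oxygens, while C1', the other carbon ortho to O2', carries the acyl group. An allyl group delivered from O2' can therefore only end at C3'.
- Stereochemistry: the single stereocenter (Cα, R) comes from (R)-danshensu; no step breaks a bond at it.
- The tertiary allyl ether is installed before the ketone is built, because a ketone-chelated 2'-OH is a poor nucleophile and an ortho-silyloxy aryllithium would suffer retro-Brook migration.

Key step: step 7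

Assumption: (R)-danshensu is used as the free acid; if only the sodium salt is at hand it is acidified and extracted before step 1, which does not change the chemistry.

**Route**

Step 1
Reactants: 1 (R)-danshensu, (2R)-3-(3,4-dihydroxyphenyl)-2-hydroxypropanoic acid
Product: 2 (2R)-3-(3,4-dihydroxyphenyl)-2-hydroxy-N-methoxy-N-methylpropanamide
Conditions: MeNH(OMe)·HCl, EDC·HCl, HOBt, N-methylmorpholine, DMF, 0 °C → rt, argon
Reagents that add atoms: N,O-dimethylhydroxylamine hydrochloride, CNOC.Cl
Why: Carbodiimide/HOBt amide coupling, in which the amine nitrogen outcompetes the phenolic and secondary hydroxyls for the active ester, and the near-neutral, non-enolising medium leaves the Cα center untouched.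

Step 2
Reactants: 2 (2R)-3-(3,4-dihydroxyphenyl)-2-hydroxy-N-methoxy-N-methylpropanamide
Product: 3 (2R)-2-(tert-butyldimethylsilyloxy)-3-[3,4-bis(tert-butyldimethylsilyloxy)phenyl]-N-methoxy-N-methylpropanamide
Conditions: TBSCl (excess), imidazole, DMF, rt
Reagents that add atoms: tert-butyldimethylsilyl chloride (TBSCl), CC(C)(C)[Si](C)(C)Cl
Why: Standard imidazole-promoted silyl ether formation should cap both phenols and the secondary alcohol without breaking any bond at the stereocenter.

Step 3
Reactants: 4 4-bromoresorcinol (4-bromobenzene-1,3-diol)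
Product: 5 2-bromo-5-(tert-butyldimethylsilyloxy)phenol
Conditions: TBSCl (1.0 equiv), imidazole, DMF, −20 → 0 °C
Reagents that add atoms: tert-butyldimethylsilyl chloride (TBSCl), CC(C)(C)[Si](C)(C)Cl
Why: Sterically controlled mono-silylation, since the hydroxyl para to bromine is unhindered while the one ortho to bromine is shielded and hydrogen-bonded to the halogen, so one equivalent of the bulky chloride should go to the former (isomer and bis-ether are separable).

Step 4
Reactants: 6 2-methylbut-3-en-2-ol
Product: 7 tert-butyl 2-methylbut-3-en-2-yl carbonate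
Conditions: n-BuLi, THF, −78 → 0 °C; Boc2O, 0 °C → rt; H2O work-up
Reagents that add atoms: di-tert-butyl dicarbonate (Boc2O), CC(C)(C)OC(=O)OC(=O)OC(C)(C)C
Why: Acylation of the lithium alkoxide of the tertiary allylic alcohol by the dicarbonate is the usual way to such mixed carbonates for allylic substitution.

Step 5
Reactants: 5 2-bromo-5-(tert-butyldimethylsilyloxy)phenol; 7 tert-butyl 2-methylbut-3-en-2-yl carbonate
Product: 8 1-bromo-4-(tert-butyldimethylsilyloxy)-2-(2-methylbut-3-en-2-yloxy)benzene
Conditions: Pd(PPh3)4 (5 mol %), THF, 0 °C → rt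
Reagents that add atoms: none
Why: Decarboxylative Tsuji–Trost O-allylation, in which zerovalent palladium ionises the carbonate, the released tert-butoxide deprotonates the phenol, and the phenoxide attacks the more substituted allyl terminus under kinetic control to give the tertiary ether, while the electron-rich aryl bromide should not undergo oxidative addition at this temperature.

Step 6
Reactants: 8 1-bromo-4-(tert-butyldimethylsilyloxy)-2-(2-methylbut-3-en-2-yloxy)benzene; 3 (2R)-2-(tert-butyldimethylsilyloxy)-3-[3,4-bis(tert-butyldimethylsilyloxy)phenyl]-N-methoxy-N-methylpropanamide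
Product: 11 (2R)-2-(tert-butyldimethylsilyloxy)-1-[4-(tert-butyldimethylsilyloxy)-2-(2-methylbut-3-en-2-yloxy)phenyl]-3-[3,4-bis(tert-butyldimethylsilyloxy)phenyl]propan-1-one, via aryllithium 9 (not isolated), via lithium hemiaminal alkoxide 10 (not isolated)
Conditions: n-BuLi, THF, −78 °C; then 3, −78 → −50 °C; AcOH quench at −78 °C
Reagents that add atoms: none
Why: Bromine–lithium exchange followed by Weinreb ketone synthesis, where the chelated adduct 10 prevents over-addition, the silyl ether para to lithium cannot undergo retro-Brook migration, and at −78 °C neither cyclisation of 9 onto its vinyl group nor enolisation of the amide should compete, so the (R) center is kept.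

Step 7
Reactants: 11 (2R)-2-(tert-butyldimethylsilyloxy)-1-[4-(tert-butyldimethylsilyloxy)-2-(2-methylbut-3-en-2-yloxy)phenyl]-3-[3,4-bis(tert-butyldimethylsilyloxy)phenyl]propan-1-one
Product: 13 (2R)-2-(tert-butyldimethylsilyloxy)-1-[4-(tert-butyldimethylsilyloxy)-2-hydroxy-3-(3-methylbut-2-enyl)phenyl]-3-[3,4-bis(tert-butyldimethylsilyloxy)phenyl]propan-1-one, via 6-prenylcyclohexa-2,4-dienone 12 (not isolated)
Conditions: degassed toluene, 110 °C, sealed tube, base-washed glassware
Reagents that add atoms: none
Why: On heating, the aryl 1,1-dimethylallyl ether undergoes a concerted, suprafacial [3,3]-sigmatropic shift through a chair-like six-membered transition state in which the vinyl CH2 bonds to C3' as the O–C(CH3)2 bond breaks, giving dienone 12, which enolises to phenol 13. The closest known reaction type is the aromatic Claisen rearrangement of aryl 1,1-dimethylallyl ethers to ortho-prenyl phenols, which runs at comparatively low temperature because the tertiary O–C bond is weakened. No ring is closed (the cyclic array exists only in the transition state) and no new stereocenter remains, because the sp3 carbon C3' of 12 is lost on enolisation. The selectivity needed is C3' over C1' and C5' and carbon over oxygen attachment: C1' carries the acyl group, so a shift to it cannot rearomatise and reverts, C5' is not reachable by a single [3,3] shift from O2', and intramolecular delivery excludes the mixtures of direct prenylation. Allylic transposition turns the 1,1-dimethylallyl group into the prenyl group, and the released 2'-OH is at once hydrogen-bonded to the ketone, which disfavours chroman formation. The neutral, aprotic medium cannot enolise the ketone, so the silyl-protected (R) center should pass through unchanged.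

Step 8
Reactants: 13 (2R)-2-(tert-butyldimethylsilyloxy)-1-[4-(tert-butyldimethylsilyloxy)-2-hydroxy-3-(3-methylbut-2-enyl)phenyl]-3-[3,4-bis(tert-butyldimethylsilyloxy)phenyl]propan-1-one
Product: 14 (2R)-1-[2,4-dihydroxy-3-(3-methylbut-2-enyl)phenyl]-3-(3,4-dihydroxyphenyl)-2-hydroxypropan-1-one (CNP0408242.1)
Conditions: HF·pyridine, excess pyridine, THF, 0 °C → rt, argon
Reagents that add atoms: none
Why: Fluoride-mediated Si–O cleavage under buffered, mildly acidic conditions should remove all four silyl groups while avoiding base-induced epimerisation or α-ketol isomerisation, catechol oxidation and strong-acid cyclisation of the prenyl phenol to a chroman.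

**Compound list**

1 | (R)-danshensu, (2R)-3-(3,4-dihydroxyphenyl)-2-hydroxypropanoic acid | O=C(O)[C@H](O)Cc1ccc(O)c(O)c1 | starting material
2 | (2R)-3-(3,4-dihydroxyphenyl)-2-hydroxy-N-methoxy-N-methylpropanamide | CON(C)C(=O)[C@H](O)Cc1ccc(O)c(O)c1 | intermediate
3 | (2R)-2-(tert-butyldimethylsilyloxy)-3-[3,4-bis(tert-butyldimethylsilyloxy)phenyl]-N-methoxy-N-methylpropanamide | CON(C)C(=O)[C@H](O[Si](C)(C)C(C)(C)C)Cc1ccc(O[Si](C)(C)C(C)(C)C)c(O[Si](C)(C)C(C)(C)C)c1 | intermediate
4 | 4-bromoresorcinol (4-bromobenzene-1,3-diol) | Oc1ccc(Br)c(O)c1 | starting material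
5 | 2-bromo-5-(tert-butyldimethylsilyloxy)phenol | CC(C)(C)[Si](C)(C)Oc1ccc(Br)c(O)c1 | intermediate
6 | 2-methylbut-3-en-2-ol | C=CC(C)(C)O | starting material
7 | tert-butyl 2-methylbut-3-en-2-yl carbonate | C=CC(C)(C)OC(=O)OC(C)(C)C | intermediate
8 | 1-bromo-4-(tert-butyldimethylsilyloxy)-2-(2-methylbut-3-en-2-yloxy)benzene | C=CC(C)(C)Oc1cc(O[Si](C)(C)C(C)(C)C)ccc1Br | intermediate
9 | [4-(tert-butyldimethylsilyloxy)-2-(2-methylbut-3-en-2-yloxy)phenyl]lithium | C=CC(C)(C)Oc1cc(O[Si](C)(C)C(C)(C)C)ccc1[Li] | intermediate (not isolated)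
10 | lithium alkoxide of the N-methoxy-N-methyl hemiaminal formed from 9 and 3, (R) at the silyloxy carbon, carbinol carbon undefined | [Li]OC(N(C)OC)(c1ccc(O[Si](C)(C)C(C)(C)C)cc1OC(C)(C)C=C)[C@H](O[Si](C)(C)C(C)(C)C)Cc1ccc(O[Si](C)(C)C(C)(C)C)c(O[Si](C)(C)C(C)(C)C)c1 | intermediate (not isolated)
11 | (2R)-2-(tert-butyldimethylsilyloxy)-1-[4-(tert-butyldimethylsilyloxy)-2-(2-methylbut-3-en-2-yloxy)phenyl]-3-[3,4-bis(tert-butyldimethylsilyloxy)phenyl]propan-1-one | C=CC(C)(C)Oc1cc(O[Si](C)(C)C(C)(C)C)ccc1C(=O)[C@H](O[Si](C)(C)C(C)(C)C)Cc1ccc(O[Si](C)(C)C(C)(C)C)c(O[Si](C)(C)C(C)(C)C)c1 | intermediate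
12 | 2-[(2R)-2-(tert-butyldimethylsilyloxy)-3-[3,4-bis(tert-butyldimethylsilyloxy)phenyl]propanoyl]-5-(tert-butyldimethylsilyloxy)-6-(3-methylbut-2-enyl)cyclohexa-2,4-dienone, C6 undefined | CC(C)=CCC1C(=O)C(C(=O)[C@H](O[Si](C)(C)C(C)(C)C)Cc2ccc(O[Si](C)(C)C(C)(C)C)c(O[Si](C)(C)C(C)(C)C)c2)=CC=C1O[Si](C)(C)C(C)(C)C | intermediate (not isolated)
13 | (2R)-2-(tert-butyldimethylsilyloxy)-1-[4-(tert-butyldimethylsilyloxy)-2-hydroxy-3-(3-methylbut-2-enyl)phenyl]-3-[3,4-bis(tert-butyldimethylsilyloxy)phenyl]propan-1-one | CC(C)=CCc1c(O[Si](C)(C)C(C)(C)C)ccc(C(=O)[C@H](O[Si](C)(C)C(C)(C)C)Cc2ccc(O[Si](C)(C)C(C)(C)C)c(O[Si](C)(C)C(C)(C)C)c2)c1O | intermediate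
14 | (2R)-1-[2,4-dihydroxy-3-(3-methylbut-2-enyl)phenyl]-3-(3,4-dihydroxyphenyl)-2-hydroxypropan-1-one (CNP0408242.1) | CC(C)=CCc1c(O)ccc(C(=O)[C@H](O)Cc2ccc(O)c(O)c2)c1O | target

**Count and risks**

Total steps: 8. Longest linear sequence: 5 steps (steps 1, 2, 6, 7, 8 from danshensu; equally steps 3, 5, 6, 7, 8 from 4-bromoresorcinol).

Step 7. The tertiary allyl group may be lost as isoprene by heterolysis, because the ortho-acyl phenoxide is a good leaving group, in competition with the sigmatropic shift. The fallback moves the rearrangement forward to the bromoarene, whose phenoxide is a poorer leaving group; it sets out from 8 and rejoins the route at 13. Compound 8 is heated in toluene at 110 °C. The [3,3] shift gives 2-bromo-5-(tert-butyldimethylsilyloxy)-6-(3-methylbut-2-enyl)cyclohexa-2,4-dienone F1 (not isolated), which enolises to 6-bromo-3-(tert-butyldimethylsilyloxy)-2-(3-methylbut-2-enyl)phenol F2. Two equivalents of n-BuLi in THF (−78 → −20 °C) deprotonate the phenol and exchange the bromine, giving lithium 6-lithio-3-(tert-butyldimethylsilyloxy)-2-(3-methylbut-2-enyl)phenoxide F3. Acylation of this by Weinreb amide 3 gives the dilithium hemiaminal adduct F4, which collapses on cold AcOH quench to 13.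

Step 6. Addition of the hindered ortho-alkoxy aryllithium to the amide may be slow, so that cyclisation of 9 onto its vinyl group or proton abstraction at the amide α-position takes over. The fallback uses a more electrophilic partner; it sets out from 3 and rejoins the route at 11. Amide 3 is reduced with i-Bu2AlH (THF, −78 °C) through the diisobutylaluminium hemiaminal F5 (not isolated) to (2R)-2-(tert-butyldimethylsilyloxy)-3-[3,4-bis(tert-butyldimethylsilyloxy)phenyl]propanal F6. Aryllithium 9, made from 8 as in step 6, adds to F6 at −78 °C, with a cold AcOH quench to prevent 1,2-silyl migration. This gives (2R)-2-(tert-butyldimethylsilyloxy)-1-[4-(tert-butyldimethylsilyloxy)-2-(2-methylbut-3-en-2-yloxy)phenyl]-3-[3,4-bis(tert-butyldimethylsilyloxy)phenyl]propan-1-ol F7 as a mixture of carbinol epimers. Dess–Martin oxidation (NaHCO3-buffered CH2Cl2) converts both epimers to 11.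

Step 5. The phenoxide may attack the unsubstituted allyl terminus to give the linear prenyl ether, or the palladium may insert into the C–Br bond. The fallback replaces allylic substitution by propargylation and semi-hydrogenation; it sets out from 5 and rejoins the route at 8. Phenol 5 is alkylated with 3-chloro-3-methylbut-1-yne (CuCl2 cat., DBU, anhydrous MeCN, 0 °C) to give 1-bromo-4-(tert-butyldimethylsilyloxy)-2-(2-methylbut-3-yn-2-yloxy)benzene F8. Semi-hydrogenation (H2, Pd/CaCO3 poisoned with Pb(OAc)2, quinoline, EtOAc) then gives 8.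

**Further compounds**

F1 | step 7 | 2-bromo-5-(tert-butyldimethylsilyloxy)-6-(3-methylbut-2-enyl)cyclohexa-2,4-dienone | CC(C)=CCC1C(=O)C(Br)=CC=C1O[Si](C)(C)C(C)(C)C
F2 | step 7 | 6-bromo-3-(tert-butyldimethylsilyloxy)-2-(3-methylbut-2-enyl)phenol | CC(C)=CCc1c(O)c(Br)ccc1O[Si](C)(C)C(C)(C)C
F3 | step 7 | lithium 6-lithio-3-(tert-butyldimethylsilyloxy)-2-(3-methylbut-2-enyl)phenoxide | CC(C)=CCc1c(O[Li])c([Li])ccc1O[Si](C)(C)C(C)(C)C
F4 | step 7 | dilithium hemiaminal adduct of F3 and 3 | [Li]OC(N(C)OC)(c1ccc(O[Si](C)(C)C(C)(C)C)c(CC=C(C)C)c1O[Li])[C@H](O[Si](C)(C)C(C)(C)C)Cc1ccc(O[Si](C)(C)C(C)(C)C)c(O[Si](C)(C)C(C)(C)C)c1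
F5 | step 6 | diisobutylaluminium hemiaminal from 3 | CC(C)C[Al](CC(C)C)OC(N(C)OC)[C@H](O[Si](C)(C)C(C)(C)C)Cc1ccc(O[Si](C)(C)C(C)(C)C)c(O[Si](C)(C)C(C)(C)C)c1
F6 | step 6 | (2R)-2-(tert-butyldimethylsilyloxy)-3-[3,4-bis(tert-butyldimethylsilyloxy)phenyl]propanal | O=C[C@H](O[Si](C)(C)C(C)(C)C)Cc1ccc(O[Si](C)(C)C(C)(C)C)c(O[Si](C)(C)C(C)(C)C)c1
F7 | step 6 | (2R)-2-(tert-butyldimethylsilyloxy)-1-[4-(tert-butyldimethylsilyloxy)-2-(2-methylbut-3-en-2-yloxy)phenyl]-3-[3,4-bis(tert-butyldimethylsilyloxy)phenyl]propan-1-ol, C1 epimers | C=CC(C)(C)Oc1cc(O[Si](C)(C)C(C)(C)C)ccc1C(O)[C@H](O[Si](C)(C)C(C)(C)C)Cc1ccc(O[Si](C)(C)C(C)(C)C)c(O[Si](C)(C)C(C)(C)C)c1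
F8 | step 5 | 1-bromo-4-(tert-butyldimethylsilyloxy)-2-(2-methylbut-3-yn-2-yloxy)benzene | C#CC(C)(C)Oc1cc(O[Si](C)(C)C(C)(C)C)ccc1Br
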